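**Plan**

1. Retrosynthesis, in order: cut the benzylic aryl ether C–O bond (to (2S)-pinocembrin and a carbinol); cut together the C3–C3a and O1–C6a bonds of the hexahydrofuro[3,2-b]furan-2-one (an acetate C–C(=O)–O unit taken off a 2,3-dihydrofuran); open the dihydrofuran to a γ-hydroxy sulfoxide plus one formyl carbon; cut the chain at the bond made by epoxide opening with a sulfinyl carbanion.
2. Forward: the chain is joined from an epoxy alcohol and methyl p-tolyl sulfoxide, the oxolane ring is closed as a 2,3-dihydrofuran, the lactone ring is fused on in one dichloroketene annulation, the helper atoms (two Cl, S-aryl, silyl) are removed, and the aryl ether is made last.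
3. Enabling feature: the ring-fusion bond C3a–C6a is the former C5=C4 enol-ether double bond of the oxolane. A p-tolylsulfinyl group on C4 (future C6a) lets its oxygen carry dichloroketene, so carbon goes to the oxygen-bearing C5 (future C3a) and oxygen to C4, the reverse of normal enol-ether polarity.
4. Stereochemistry: Sharpless kinetic resolution sets C5 and the carbinol carbon; sulfur (from (S)-methyl p-tolyl sulfoxide) together with the C5 side chain sets C3a in the key step; C6a follows from cis ring fusion; the carbinol is inverted in the Mitsunobu step; the flavanone centre comes from (2S)-pinocembrin.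

Key step: step 6

Remark (assumptions): (2S)-pinocembrin and (S)-methyl p-tolyl sulfoxide are taken as purchased. The sulfur descriptor changes from S (alkyl sulfoxides 4–9) to R (vinyl sulfoxide 10), and the carbinol descriptor from S (reacting enantiomer of 1) to R (2), with no change in geometry; only the CIP ranking of a neighbouring carbon changes. The matched sense of sulfur in step 6 is assigned from a chair transition state with pseudo-equatorial p-tolyl.

**Route**

Step 1
Reactants: 1 (±)-1-phenylprop-2-en-1-ol
Product: 2 (R)-phenyl[(S)-oxiran-2-yl]methanol (erythro)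
Conditions: Ti(OiPr)4 (cat.), D-(−)-diisopropyl tartrate, t-BuOOH (0.45 equiv), 4 Å MS, CH2Cl2, −20 °C
Reagents that add atoms: tert-butyl hydroperoxide, CC(C)(C)OO
Why: Sharpless kinetic resolution, in which the titanium–D-(−)-tartrate catalyst should epoxidise only the (S)-enantiomer of 1 to the erythro epoxy alcohol, so the reagent sets both the carbinol and the oxirane carbon and unreacted (R)-1 is removed by chromatography.

Step 2
Reactants: 2 (R)-phenyl[(S)-oxiran-2-yl]methanol
Product: 3 triisopropyl{(R)-[(S)-oxiran-2-yl](phenyl)methoxy}silane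
Conditions: TIPSOTf, 2,6-lutidine, CH2Cl2, −78 → 0 °C
Reagents that add atoms: triisopropylsilyl triflate, CC(C)[Si](C(C)C)(C(C)C)OS(=O)(=O)C(F)(F)F
Why: Silyl ether formation with a silyl triflate at low temperature should outpace opening of the oxirane, and the bulky triisopropylsilyl group is chosen because it should not migrate to the neighbouring alkoxide of steps 3 and 4 and should withstand the zinc chloride of step 6.

Step 3
Reactants: 3 triisopropyl{(R)-[(S)-oxiran-2-yl](phenyl)methoxy}silane; 4 (S)-methyl p-tolyl sulfoxide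
Product: 6 (1R,2S)-1-phenyl-4-[(S)-p-tolylsulfinyl]-1-(triisopropylsilyloxy)butan-2-ol, via lithiomethyl p-tolyl sulfoxide 5 (not isolated)
Conditions: 4 (1.5 equiv), LDA, THF, −78 °C; then 3, −78 → 0 °C; then H2O
Reagents that add atoms: none
Why: Alkylation of an α-sulfinyl carbanion by a terminal epoxide, in which the carbanion should attack the unhindered CH2 of the oxirane so that the oxirane stereocentre becomes the carbinol carbon unchanged and sulfur keeps its configuration.

Step 4
Reactants: 6 (1R,2S)-1-phenyl-4-[(S)-p-tolylsulfinyl]-1-(triisopropylsilyloxy)butan-2-ol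
Product: 8 (5S)-5-[(R)-phenyl(triisopropylsilyloxy)methyl]-3-[(S)-p-tolylsulfinyl]oxolan-2-ol (epimers at C2 and C3), via open-chain α-formyl sulfoxide 7 (not isolated)
Conditions: LDA (3.2 equiv), THF, −78 °C; HCO2Et, −78 → 0 °C; then AcOH
Reagents that add atoms: ethyl formate, CCOC=O
Why: Claisen-type C-formylation of the α-sulfinyl carbanion (the third equivalent of base covers the acidic product), after which the γ-hydroxyl should close onto the new aldehyde as the five-membered lactol, whose two new centres are left as a mixture because both become sp2 in step 5.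

Step 5
Reactants: 8 (5S)-5-[(R)-phenyl(triisopropylsilyloxy)methyl]-3-[(S)-p-tolylsulfinyl]oxolan-2-ol
Product: 10 (2S)-2-[(R)-phenyl(triisopropylsilyloxy)methyl]-4-[(R)-p-tolylsulfinyl]-2,3-dihydrofuran, via lactol mesylate 9 (not isolated)
Conditions: MsCl, Et3N, CH2Cl2, −20 → 0 °C
Reagents that add atoms: none
Why: Mesylation of the anomeric hydroxyl followed by base-induced loss of methanesulfonate and of the proton acidified by the sulfinyl group (E1cB-type dehydration) should give the sulfinyl enol ether without heating, which avoids thermal sulfoxide elimination.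

Step 6
Reactants: 10 (2S)-2-[(R)-phenyl(triisopropylsilyloxy)methyl]-4-[(R)-p-tolylsulfinyl]-2,3-dihydrofuran
Product: 13 (3aS,5S,6aS)-3,3-dichloro-5-[(R)-phenyl(triisopropylsilyloxy)methyl]-6a-(p-tolylsulfanyl)hexahydrofuro[3,2-b]furan-2-one, via oxysulfonium dichloroenolate 11 (not isolated), via thionium carboxylate 12 (not isolated)
Conditions: Cl3CCOCl (3 equiv), Zn–Cu couple, Et2O, −40 → 0 °C
Reagents that add atoms: trichloroacetyl chloride, ClC(Cl)(Cl)C(Cl)=O
Why: Proposed new method: the sulfinyl oxygen of 10 should add to dichloroketene to give oxysulfonium enolate 11, whose dichloroenolate carbon is passed by a [3,3]-sigmatropic shift (S–O broken, C–C made) to C5 of the dihydrofuran, an oxocarbenium-like carbon in the vinyloxysulfonium ion, leaving thionium carboxylate 12, whose carboxylate then adds to the thionium carbon C4. The closest known reaction type is the Marino lactonisation of simple and cycloalkenyl aryl sulfoxides with dichloroketene, which to the best of knowledge has not been shown for a sulfoxide on the β-carbon of a cyclic enol ether. The lactone ring closes by 5-exo-trig attack of the carboxylate on C4, and because the tether is already fixed on one face of C5 only the cis-fused ring can form. C3a (the former C5) is set by suprafacial delivery from sulfur: in the chair-like transition state with pseudo-equatorial p-tolyl, (R)-sulfur places the S–O bond on the ring face anti to the C2 side chain, so sulfur and the C2 stereocentre should reinforce each other, and C6a follows from the cis fusion. The step needs regioselectivity (carbon to the oxygen-bearing C5, oxygen to C4), which the position of the sulfinyl group secures, and chemoselectivity over [2+2] addition to the double bond, which the electron-poor character of the sulfinyl-substituted alkene secures.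

Step 7
Reactants: 13 (3aS,5S,6aS)-3,3-dichloro-5-[(R)-phenyl(triisopropylsilyloxy)methyl]-6a-(p-tolylsulfanyl)hexahydrofuro[3,2-b]furan-2-one
Product: 14 (3aR,5S,6aR)-5-[(R)-phenyl(triisopropylsilyloxy)methyl]hexahydrofuro[3,2-b]furan-2-one
Conditions: Bu3SnH (5 equiv), AIBN (cat.), toluene, 110 °C
Reagents that add atoms: none
Why: Radical chain reduction with Bu3SnH should cleave both C–Cl bonds α to the carbonyl and the C–S bond of the O,S-acetal carbon, and the bridgehead α-oxy radical can take up hydrogen only on the convex face, which gives the cis-fused lactone and fixes C6a.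

Step 8
Reactants: 14 (3aR,5S,6aR)-5-[(R)-phenyl(triisopropylsilyloxy)methyl]hexahydrofuro[3,2-b]furan-2-one
Product: 15 (3aR,5S,6aR)-5-[(R)-hydroxy(phenyl)methyl]hexahydrofuro[3,2-b]furan-2-one
Conditions: HF·pyridine, pyridine, THF, 0 °C → rt
Reagents that add atoms: none
Why: Fluoride cleavage of the silyl ether under buffered, non-basic conditions should leave the lactone and its base-sensitive β-alkoxy linkage untouched.

Step 9
Reactants: 15 (3aR,5S,6aR)-5-[(R)-hydroxy(phenyl)methyl]hexahydrofuro[3,2-b]furan-2-one; 16 (2S)-pinocembrin [(2S)-5,7-dihydroxy-2-phenylchroman-4-one]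
Product: 17 (3aR,5S,6aR)-5-[(S)-{[(2S)-5-hydroxy-4-oxo-2-phenylchroman-7-yl]oxy}(phenyl)methyl]hexahydrofuro[3,2-b]furan-2-one (target)
Conditions: PPh3, DIAD, THF, 0 °C → rt
Reagents that add atoms: none
Why: Mitsunobu etherification, in which the acidic, unchelated 7-hydroxyl of 16 (the 5-hydroxyl is hydrogen-bonded to the ketone) should displace the oxyphosphonium of 15 with inversion, turning the (R)-carbinol into the (S)-aryl ether while the near-neutral conditions spare the flavanone stereocentre.

**Compound list**

1 | (±)-1-phenylprop-2-en-1-ol | C=CC(O)c1ccccc1 | starting material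
2 | (R)-phenyl[(S)-oxiran-2-yl]methanol | C1O[C@@H]1[C@H](O)c1ccccc1 | intermediate
3 | triisopropyl{(R)-[(S)-oxiran-2-yl](phenyl)methoxy}silane | C1O[C@@H]1[C@H](O[Si](C(C)C)(C(C)C)C(C)C)c1ccccc1 | intermediate
4 | (S)-methyl p-tolyl sulfoxide | C[S@](=O)c1ccc(C)cc1 | starting material
5 | lithiomethyl p-tolyl sulfoxide | [Li]C[S@](=O)c1ccc(C)cc1 | intermediate (not isolated)
6 | (1R,2S)-1-phenyl-4-[(S)-p-tolylsulfinyl]-1-(triisopropylsilyloxy)butan-2-ol | O[C@@H](CC[S@](=O)c1ccc(C)cc1)[C@H](O[Si](C(C)C)(C(C)C)C(C)C)c1ccccc1 | intermediate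
7 | open-chain α-formyl sulfoxide, (4S,5R)-4-hydroxy-5-phenyl-2-[(S)-p-tolylsulfinyl]-5-(triisopropylsilyloxy)pentanal | O=CC(C[C@H](O)[C@H](O[Si](C(C)C)(C(C)C)C(C)C)c1ccccc1)[S@](=O)c1ccc(C)cc1 | intermediate (not isolated)
8 | (5S)-5-[(R)-phenyl(triisopropylsilyloxy)methyl]-3-[(S)-p-tolylsulfinyl]oxolan-2-ol | OC1O[C@H]([C@H](O[Si](C(C)C)(C(C)C)C(C)C)c2ccccc2)CC1[S@](=O)c1ccc(C)cc1 | intermediate
9 | lactol mesylate of 8 | CS(=O)(=O)OC1O[C@H]([C@H](O[Si](C(C)C)(C(C)C)C(C)C)c2ccccc2)CC1[S@](=O)c1ccc(C)cc1 | intermediate (not isolated)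
10 | (2S)-2-[(R)-phenyl(triisopropylsilyloxy)methyl]-4-[(R)-p-tolylsulfinyl]-2,3-dihydrofuran | O1C=C([S@](=O)c2ccc(C)cc2)C[C@H]1[C@H](O[Si](C(C)C)(C(C)C)C(C)C)c1ccccc1 | intermediate
11 | oxysulfonium dichloroenolate (O-acylated sulfoxide zwitterion) | O1C=C([S@+](OC([O-])=C(Cl)Cl)c2ccc(C)cc2)C[C@H]1[C@H](O[Si](C(C)C)(C(C)C)C(C)C)c1ccccc1 | intermediate (not isolated)
12 | thionium carboxylate | [O-]C(=O)C(Cl)(Cl)[C@H]1O[C@H]([C@H](O[Si](C(C)C)(C(C)C)C(C)C)c2ccccc2)CC1=[S+]c1ccc(C)cc1 | intermediate (not isolated)
13 | (3aS,5S,6aS)-3,3-dichloro-5-[(R)-phenyl(triisopropylsilyloxy)methyl]-6a-(p-tolylsulfanyl)hexahydrofuro[3,2-b]furan-2-one | O=C1C(Cl)(Cl)[C@H]2O[C@H]([C@H](O[Si](C(C)C)(C(C)C)C(C)C)c3ccccc3)C[C@@]2(Sc2ccc(C)cc2)O1 | intermediate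
14 | (3aR,5S,6aR)-5-[(R)-phenyl(triisopropylsilyloxy)methyl]hexahydrofuro[3,2-b]furan-2-one | O=C1C[C@H]2O[C@H]([C@H](O[Si](C(C)C)(C(C)C)C(C)C)c3ccccc3)C[C@H]2O1 | intermediate
15 | (3aR,5S,6aR)-5-[(R)-hydroxy(phenyl)methyl]hexahydrofuro[3,2-b]furan-2-one | O=C1C[C@H]2O[C@H]([C@H](O)c3ccccc3)C[C@H]2O1 | intermediate
16 | (2S)-pinocembrin | Oc1cc(O)c2c(c1)O[C@H](c1ccccc1)CC2=O | starting material
17 | (3aR,5S,6aR)-5-[(S)-{[(2S)-5-hydroxy-4-oxo-2-phenylchroman-7-yl]oxy}(phenyl)methyl]hexahydrofuro[3,2-b]furan-2-one | O=C1C[C@H]2O[C@H]([C@@H](Oc3cc(O)c4c(c3)O[C@H](c3ccccc3)CC4=O)c3ccccc3)C[C@H]2O1 | target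

**Count and risks**

Total steps: 9. Longest linear sequence: 9 steps (1 → 17).

Steps most likely to fail:

Step 6 (bears the label). What may go wrong: poor facial selectivity in the sigmatropic transfer if the assumed transition-state preference does not hold, reductive deoxygenation of the sulfoxide by zinc before O-acylation, or proton loss from the thionium ion instead of lactonisation. The fallback uses known chemistry, sets out from 3 and comes back at 14. Opening of 3 with lithium acetylide–ethylenediamine complex in DMSO should give the homopropargylic alcohol (1R,2S)-1-phenyl-1-(triisopropylsilyloxy)pent-4-yn-2-ol F1. Alkynol cycloisomerisation with Mo(CO)6, Et3N and light in Et2O should give (2S)-2-[(R)-phenyl(triisopropylsilyloxy)methyl]-2,3-dihydrofuran F2. Dichloroketene [2+2] cycloaddition (Cl3CCOCl, Zn–Cu couple, Et2O), anti to the side chain and with CCl2 on the acetal carbon, should give the cyclobutanone (1S,3S,5R)-7,7-dichloro-3-[(R)-phenyl(triisopropylsilyloxy)methyl]-2-oxabicyclo[3.2.0]heptan-6-one F3. Baeyer–Villiger oxidation (mCPBA, NaHCO3, CH2Cl2), with migration of the non-chlorinated bridgehead carbon, should give (3aS,5S,6aR)-3,3-dichloro-5-[(R)-phenyl(triisopropylsilyloxy)methyl]hexahydrofuro[3,2-b]furan-2-one F4. Zn in AcOH should then remove both chlorines to give 14. In this fallback the two bonds are made in two operations instead of one.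

Step 3. What may go wrong: slow ring opening of the oxirane by the weakly nucleophilic sulfinyl carbanion, with proton transfer and decomposition competing. The fallback sets out from 3 and comes back at 6. The more nucleophilic p-tolylthiomethyllithium (from methyl p-tolyl sulfide, n-BuLi and TMEDA in THF) should open 3 to the hydroxy sulfide (1R,2S)-1-phenyl-4-(p-tolylsulfanyl)-1-(triisopropylsilyloxy)butan-2-ol F5. Sulfur is then oxidised by a Kagan oxidation (Ti(OiPr)4, diethyl tartrate as the single enantiomer that gives the (S)-sulfoxide, H2O, cumene hydroperoxide, CH2Cl2, −20 °C). The sulfur epimers are diastereomers and can be separated, which gives 6.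

Step 9. What may go wrong: elimination or ionisation at the activated benzylic carbinol with loss of stereochemical integrity, or low conversion at the hindered centre. The fallback sets out from 15 and comes back at 17. Sulfonylation (MsCl, Et3N, CH2Cl2, −20 °C) should give the mesylate (R)-[(3aR,5S,6aR)-2-oxohexahydrofuro[3,2-b]furan-5-yl](phenyl)methyl methanesulfonate F6. Direct SN2 displacement with the 7-phenoxide of 16 (K2CO3, acetone, rt) should then give 17 with the same inversion.

Further compounds
F1 | step 6 | (1R,2S)-1-phenyl-1-(triisopropylsilyloxy)pent-4-yn-2-ol | C#CC[C@H](O)[C@H](O[Si](C(C)C)(C(C)C)C(C)C)c1ccccc1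
F2 | step 6 | (2S)-2-[(R)-phenyl(triisopropylsilyloxy)methyl]-2,3-dihydrofuran | O1C=CC[C@H]1[C@H](O[Si](C(C)C)(C(C)C)C(C)C)c1ccccc1
F3 | step 6 | (1S,3S,5R)-7,7-dichloro-3-[(R)-phenyl(triisopropylsilyloxy)methyl]-2-oxabicyclo[3.2.0]heptan-6-one | O=C1C(Cl)(Cl)[C@H]2O[C@H]([C@H](O[Si](C(C)C)(C(C)C)C(C)C)c3ccccc3)C[C@H]21
F4 | step 6 | (3aS,5S,6aR)-3,3-dichloro-5-[(R)-phenyl(triisopropylsilyloxy)methyl]hexahydrofuro[3,2-b]furan-2-one | O=C1C(Cl)(Cl)[C@H]2O[C@H]([C@H](O[Si](C(C)C)(C(C)C)C(C)C)c3ccccc3)C[C@H]2O1
F5 | step 3 | (1R,2S)-1-phenyl-4-(p-tolylsulfanyl)-1-(triisopropylsilyloxy)butan-2-ol | O[C@@H](CCSc1ccc(C)cc1)[C@H](O[Si](C(C)C)(C(C)C)C(C)C)c1ccccc1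
F6 | step 9 | (R)-[(3aR,5S,6aR)-2-oxohexahydrofuro[3,2-b]furan-5-yl](phenyl)methyl methanesulfonate | O=C1C[C@H]2O[C@H]([C@H](OS(C)(=O)=O)c3ccccc3)C[C@H]2O1
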